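**Retrosynthetic overview**
- Feature: the seven-membered ring C1-C10-C9-C8-C7-C6-C5 is read as a para-disubstituted benzene ring (C1, C6, C7, C8, C9, C10; C14 on C8, the C2-C3 chain on C1). One extra carbon, C5, is inserted into its C1-C6 bond, and C5 is the α-carbon of a C4 ketone.
- Ring order: the arene comes first. One operation, the intramolecular Buchner reaction of diazoketone 10 to the achiral dihydroazulenone 13, then closes the five-membered ring C1-C5 and expands the benzene ring to the seven-membered ring.
- Five-membered ring next: CBS reduction sets C4, and its hydroxyl group steers a cyclopropanation of C1=C5. Reductive opening of the cyclopropyl ketone unveils C15 on C1 and 5α-H, and isopropyl addition rebuilds C4 as the tertiary carbinol.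
- Seven-membered ring last, with every oxygen delivered to the α face, away from the axial C15. Singlet oxygen adds across C6/C9, followed by Kornblum-DeLaMare opening and C6 acylation. The C9 ketone is then traded for a C9=C10 alkene, whose syn-dihydroxylation sets 9α,10α.
- The C14 pivalate, carried from the first step, leaves in a final palladium-formate allylic hydrogenolysis that moves C7=C8 to the C8=C14 methylene.

Key step: step 5

Remark: daucane numbering is used for all bicyclic compounds and β is the face that carries C15 in the target; read this way the target SMILES is (1S,4R,5S,6S,9R,10S), that is 1β-methyl, 4β-OH, 5α-H (trans fusion), 6α-acyloxy, 9α-OH, 10α-OH.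

**Step 1**
Reactants: 1 4-bromobenzyl alcohol; 2 pivaloyl chloride
Product: 3 4-bromobenzyl pivalate
Conditions: PivCl, Et3N, DMAP (cat.), CH2Cl2, 0 °C to rt
Reagents that add atoms: pivaloyl chloride CC(C)(C)C(Cl)=O
Why: DMAP-catalysed acylation of a primary benzylic alcohol is routine, and the hindered pivalate is chosen because it must outlast borane, zinc carbenoid, SmI2 and Grignard steps and finally serve as the allylic leaving group on C14.

**Step 2**
Reactants: 3 4-bromobenzyl pivalate; 4 acrylic acid
Product: 5 (E)-3-[4-(pivaloyloxymethyl)phenyl]prop-2-enoic acid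
Conditions: Pd(OAc)2 (cat.), P(o-tol)3, Et3N, MeCN, 85 °C; then aq. HCl
Reagents that add atoms: acrylic acid C=CC(=O)O
Why: Mizoroki-Heck arylation of acrylic acid gives the E-cinnamic acid directly, so no ester has to be hydrolysed later beside the pivalate, and the benzylic ester is inert to zerovalent palladium carrying a triarylphosphine.

**Step 3**
Reactants: 5 (E)-3-[4-(pivaloyloxymethyl)phenyl]prop-2-enoic acid
Product: 6 3-[4-(pivaloyloxymethyl)phenyl]propanoic acid
Conditions: H2 (1 atm), Pd/C, Ph2S (cat.), EtOAc, rt
Reagents that add atoms: none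
Why: Heterogeneous hydrogenation saturates the cinnamic double bond, and the diphenyl sulfide poison suppresses the hydrogenolysis of the benzylic C-O bond that unpoisoned Pd/C would cause.

**Step 4**
Reactants: 6 3-[4-(pivaloyloxymethyl)phenyl]propanoic acid; 7 (trimethylsilyl)diazomethane
Product: 10 1-diazo-4-[4-(pivaloyloxymethyl)phenyl]butan-2-one, via acid chloride 8 (not isolated), via C-silyl diazoketone 9 (not isolated)
Conditions: (COCl)2, DMF (cat.), CH2Cl2, 0 °C to rt, evaporate; TMSCHN2, Et3N, THF-MeCN, 0 °C; aq. NaHCO3
Reagents that add atoms: (trimethylsilyl)diazomethane C[Si](C)(C)C=[N+]=[N-]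
Why: This is the C-acylation of a diazoalkane by an acid chloride (the diazoketone stage of the Arndt-Eistert sequence, run with the safer silyl reagent), in which triethylamine takes up HCl so that no chloromethyl ketone forms and the C-silyl group of 9 falls off on aqueous work-up.

**Step 5**
Reactants: 10 1-diazo-4-[4-(pivaloyloxymethyl)phenyl]butan-2-one
Product: 13 6-(pivaloyloxymethyl)-3,4-dihydroazulen-1(2H)-one, via norcaradiene 11 (not isolated), via 8aH-azulenone 12 (not isolated)
Conditions: Rh2(OAc)4 (cat.), CH2Cl2, reflux, slow addition of 10 at high dilution; then Et3N (cat.), rt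
Reagents that add atoms: none
Why: Rh2(OAc)4 expels dinitrogen from 10, and the electrophilic rhodium carbenoid at C5 adds across the ipso/ortho bond C1-C6 of the tethered arene, forming C5-C1 and C5-C6 in one event (norcaradiene 11). The closest known reaction type is exactly this one, the intramolecular Buchner reaction of 1-diazo-4-arylbutan-2-ones to hydroazulenones. The five-membered ring C1-C2-C3-C4-C5 closes in the intramolecular [2+1] cycloaddition through the three-atom tether, and the seven-membered ring arises by thermal disrotatory 6π electrocyclic opening of the C1-C6 bond of 11 to cycloheptatriene 12, a one-carbon expansion of the benzene ring. Triethylamine then removes the C5 hydrogen, which is α to the ketone and doubly allylic, and reprotonation of the extended enolate at C10 gives the tetrasubstituted enone 13. The stereocentres of 11 and 12 are racemic and transient and vanish in achiral 13, so no stereocontrol is required here. The step needs arene addition to win over carbene dimerisation, over insertion into the C2 or C3 C-H bonds and over acid-induced collapse of 12 to a 2-tetralone, which the tether length (those insertions would give three- or four-membered rings), slow addition at high dilution and acid-free handling secure, while the para position of the pivaloyloxymethyl group makes the two ortho bonds equivalent so that C14 can only arrive on C8.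

**Step 6**
Reactants: 13 6-(pivaloyloxymethyl)-3,4-dihydroazulen-1(2H)-one
Product: 14 (1S)-6-(pivaloyloxymethyl)-1,2,3,4-tetrahydroazulen-1-ol (4β-OH)
Conditions: (R)-2-methyl-CBS-oxazaborolidine (cat.), catecholborane, toluene, -78 °C; aq. NaHCO3
Reagents that add atoms: none
Why: In this Corey-Bakshi-Shibata reduction the ketone binds to the catalyst boron anti to its larger, fully substituted alkenyl flank C5, so the (R)-catalyst should deliver hydride to the face that gives the 4S (4β) alcohol, and catecholborane at low temperature reduces the carbonyl 1,2 without hydroborating the triene.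

**Step 7**
Reactants: 14 (1S)-6-(pivaloyloxymethyl)-1,2,3,4-tetrahydroazulen-1-ol; 15 diiodomethane
Product: 16 4β-hydroxy-1β,5β-methano diene (C15 methylene bridging C1 and C5 on the face of the 4-OH; C6=C7, C8=C9, CH2OPiv on C8)
Conditions: Et2Zn, CH2I2, CH2Cl2, -20 to 0 °C; aq. NH4Cl
Reagents that add atoms: diiodomethane ICI
Why: In this hydroxyl-directed Simmons-Smith cyclopropanation (Furukawa reagent) the zinc alkoxide of 14 holds the carbenoid over the adjacent allylic and most electron-rich C1=C5 bond, so CH2 should add there and on the face of the hydroxyl group, which sets C1 and C5 with C15 on the β face.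

**Step 8**
Reactants: 16 4β-hydroxy-1β,5β-methano diene
Product: 17 cyclopropyl ketone (C4=O, C15 bridge β, C6=C7, C8=C9)
Conditions: Dess-Martin periodinane, NaHCO3, CH2Cl2, 0 °C
Reagents that add atoms: none
Why: Buffered Dess-Martin oxidation converts the acid-sensitive cyclopropyl carbinol into the ketone under neutral conditions without touching diene, cyclopropane or ester, and the C4 stereocentre, having relayed its information to C1 and C5, is given up.

**Step 9**
Reactants: 17 cyclopropyl ketone
Product: 18 trans-fused 1β-methyl-5α-H bicyclo[5.3.0]deca-6,8-dien-4-one (daucane numbering) with CH2OPiv on C8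
Conditions: SmI2, t-BuOH, THF-DMPU, -78 to -20 °C; pH 7 buffer
Reagents that add atoms: none
Why: In this reductive opening of a cyclopropyl ketone by divalent samarium the ketyl should cleave the exocyclic C5-C15 bond, which is aligned with the carbonyl π system, rather than the fusion bond C1-C5 lying in its nodal plane, the primary radical is reduced and protonated to the C15 methyl, and the extended enolate is protonated kinetically at its α-carbon C5 from the α face opposite the new angular methyl, which sets 5α-H and the trans fusion while C1 is kept.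

**Step 10**
Reactants: 18 trans-fused dienone; 19 isopropylmagnesium chloride
Product: 20 14-pivaloyloxydauca-6,8-dien-4β-ol (4α-isopropyl, 5α-H, 1β-methyl)
Conditions: i-PrMgCl, LaCl3·2LiCl, THF, -20 to 0 °C; aq. NH4Cl
Reagents that add atoms: isopropylmagnesium chloride CC(C)[Mg]Cl
Why: This is a lanthanum-promoted Grignard 1,2-addition in which the salt activates the carbonyl and holds back enolisation of the acidic C5-H and β-hydride reduction, the nucleophile should come from the α face because the pseudo-axial C15 methyl and C6 cover the β face, which sets C4 as 4β-OH (4R), and the hindered pivalate reacts more slowly than the ketone.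

**Step 11**
Reactants: 20 14-pivaloyloxydauca-6,8-dien-4β-ol
Product: 22 4β,6α-dihydroxy-14-pivaloyloxydauc-7-en-9-one, via endoperoxide 21 (not isolated)
Conditions: O2, tetraphenylporphyrin (cat.), visible light, CH2Cl2, -40 °C; Ar purge; then Et3N, 0 °C to rt
Reagents that add atoms: dioxygen O=O
Why: Singlet oxygen should add in a [4+2] sense to the s-cis diene C6-C9 from the α face, because the flap carbon C1 and its axial methyl cover the β face of the trans-fused ring, which sets 6α-O and 9α-O in 21, and the Kornblum-DeLaMare fragmentation should then remove the more accessible H9 (next to the C10 methylene, whereas H6 is flanked by the branched C5 and by the C4 carbinol, whose hydroxyl can hydrogen-bond to the departing O6) to give the C9 enone and the 6α-alcohol.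

**Step 12**
Reactants: 22 4β,6α-dihydroxy-14-pivaloyloxydauc-7-en-9-one; 23 isovaleric anhydride
Product: 24 6α-isovaleryloxy-4β-hydroxy-14-pivaloyloxydauc-7-en-9-one
Conditions: isovaleric anhydride, DMAP (cat.), Et3N, CH2Cl2, 0 °C to rt
Reagents that add atoms: isovaleric anhydride CC(C)CC(=O)OC(=O)CC(C)C
Why: DMAP-catalysed acyl transfer esterifies the only secondary alcohol while the tertiary, isopropyl-flanked 4-OH stays free, and acylating at this point lets the final ester double as the C6 protecting group.

**Step 13**
Reactants: 24 6α-isovaleryloxy-4β-hydroxy-14-pivaloyloxydauc-7-en-9-one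
Product: 25 6α-isovaleryloxy-14-pivaloyloxydauc-7-ene-4β,9β-diol
Conditions: NaBH4, CeCl3·7H2O, MeOH, -78 to -40 °C
Reagents that add atoms: none
Why: Luche reduction gives 1,2-reduction of the enone beside both esters, and hydride is expected from the open α face because the axial C15 leans over the β face of C9, which gives the pseudo-axial 9β-alcohol, a configuration that only serves to align the next elimination and is then lost.

**Step 14**
Reactants: 25 6α-isovaleryloxy-14-pivaloyloxydauc-7-ene-4β,9β-diol
Product: 27 6α-isovaleryloxy-14-pivaloyloxydauca-7,9-dien-4β-ol, via 9β-mesylate 26 (not isolated)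
Conditions: Ms2O, Et3N, CH2Cl2, -30 °C; then DBU, -30 °C to rt
Reagents that add atoms: none
Why: Sulfonylation of the only secondary alcohol is followed by base-induced E2 elimination, in which the pseudo-axial 9β-mesylate is antiperiplanar to the axial 10α-H on the open face and C8 carries no hydrogen, so 1,2-elimination can only give the conjugated C7=C8-C9=C10 diene, and chloride-free Ms2O avoids allylic chloride formation.

**Step 15**
Reactants: 27 6α-isovaleryloxy-14-pivaloyloxydauca-7,9-dien-4β-ol
Product: 28 6α-isovaleryloxy-14-pivaloyloxydauc-7-ene-4β,9α,10α-triol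
Conditions: OsO4 (cat.), NMO, acetone-H2O, 0 °C; aq. Na2SO3
Reagents that add atoms: N-methylmorpholine N-oxide C[N+]1([O-])CCOCC1; water O; both oxygens are passed on through OsO4 O=[Os](=O)(=O)=O
Why: In this Upjohn dihydroxylation OsO4 should add suprafacially to C9=C10 rather than to C7=C8, which is trisubstituted, more hindered and deactivated by two allylic acyloxy groups, and it should add from the α face because the C15 methyl on the neighbouring C1 stands axially over the β face, so 9α-OH and 10α-OH are set together as the cis-diol.

**Step 16**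
Reactants: 28 6α-isovaleryloxy-14-pivaloyloxydauc-7-ene-4β,9α,10α-triol
Product: 29 6α-isovaleryloxydauc-8(14)-ene-4β,9α,10α-triol (CNP0204264.1)
Conditions: Pd2(dba)3·CHCl3 (cat.), n-Bu3P, HCO2H, Et3N, THF, 50 °C
Reagents that add atoms: none
Why: This is a palladium-formate allylic hydrogenolysis (Tsuji-Trost ionisation, decarboxylation, hydride transfer) in which, with n-Bu3P, hydride passes from palladium to the more substituted allyl terminus C7 and leaves the less substituted C8=C14 methylene, the primary pivalate ionises in preference to the 6α-ester, whose pseudo-equatorial C-O bond is poorly aligned with the π bond and whose anti face is blocked by C15, and no stereocentre is touched.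

**Compound list**
1 | 4-bromobenzyl alcohol | OCc1ccc(Br)cc1 | starting material
2 | pivaloyl chloride | CC(C)(C)C(Cl)=O | starting material
3 | 4-bromobenzyl pivalate | CC(C)(C)C(=O)OCc1ccc(Br)cc1 | intermediate
4 | acrylic acid | C=CC(=O)O | starting material
5 | (E)-3-[4-(pivaloyloxymethyl)phenyl]prop-2-enoic acid | CC(C)(C)C(=O)OCc1ccc(/C=C/C(=O)O)cc1 | intermediate
6 | 3-[4-(pivaloyloxymethyl)phenyl]propanoic acid | CC(C)(C)C(=O)OCc1ccc(CCC(=O)O)cc1 | intermediate
7 | (trimethylsilyl)diazomethane | C[Si](C)(C)C=[N+]=[N-] | starting material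
8 | 3-[4-(pivaloyloxymethyl)phenyl]propanoyl chloride | CC(C)(C)C(=O)OCc1ccc(CCC(=O)Cl)cc1 | intermediate (not isolated)
9 | 1-diazo-1-(trimethylsilyl)-4-[4-(pivaloyloxymethyl)phenyl]butan-2-one | CC(C)(C)C(=O)OCc1ccc(CCC(=O)C(=[N+]=[N-])[Si](C)(C)C)cc1 | intermediate (not isolated)
10 | 1-diazo-4-[4-(pivaloyloxymethyl)phenyl]butan-2-one | [N-]=[N+]=CC(=O)CCc1ccc(COC(=O)C(C)(C)C)cc1 | intermediate
11 | norcaradiene, cyclopropane C1-C5-C6, C7=C8, C9=C10 (racemic, transient) | O=C1CCC23C=CC(COC(=O)C(C)(C)C)=CC2C13 | intermediate (not isolated)
12 | 6-(pivaloyloxymethyl)-3,8a-dihydroazulen-1(2H)-one, C5-H, C1=C10, C8=C9, C6=C7 (racemic, transient) | O=C1CCC2=CC=C(COC(=O)C(C)(C)C)C=CC12 | intermediate (not isolated)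
13 | 6-(pivaloyloxymethyl)-3,4-dihydroazulen-1(2H)-one, C4=O, C1=C5, C6=C7, C8=C9 (achiral) | O=C1CCC2=C1C=CC(COC(=O)C(C)(C)C)=CC2 | intermediate
14 | (1S)-6-(pivaloyloxymethyl)-1,2,3,4-tetrahydroazulen-1-ol (4β-OH) | O[C@H]1CCC2=C1C=CC(COC(=O)C(C)(C)C)=CC2 | intermediate
15 | diiodomethane | ICI | starting material
16 | 4β-hydroxy-1β,5β-methano diene (C15 bridge syn to 4-OH) | O[C@H]1CC[C@@]23C[C@@]12C=CC(COC(=O)C(C)(C)C)=CC3 | intermediate
17 | cyclopropyl ketone (C4=O, C15 bridge β) | O=C1CC[C@@]23C[C@@]12C=CC(COC(=O)C(C)(C)C)=CC3 | intermediate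
18 | trans-fused 1β-methyl-5α-H dien-4-one with CH2OPiv on C8 | O=C1CC[C@]2(C)CC=C(COC(=O)C(C)(C)C)C=C[C@@H]12 | intermediate
19 | isopropylmagnesium chloride | CC(C)[Mg]Cl | starting material
20 | 14-pivaloyloxydauca-6,8-dien-4β-ol | CC(C)[C@]1(O)CC[C@]2(C)CC=C(COC(=O)C(C)(C)C)C=C[C@@H]12 | intermediate
21 | 6α,9α-epidioxy-14-pivaloyloxydauc-7-en-4β-ol | CC(C)[C@]1(O)CC[C@]2(C)C[C@@H]3OO[C@@H](C=C3COC(=O)C(C)(C)C)[C@@H]12 | intermediate (not isolated)
22 | 4β,6α-dihydroxy-14-pivaloyloxydauc-7-en-9-one | CC(C)[C@]1(O)CC[C@]2(C)CC(=O)C(COC(=O)C(C)(C)C)=C[C@H](O)[C@@H]12 | intermediate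
23 | isovaleric anhydride | CC(C)CC(=O)OC(=O)CC(C)C | starting material
24 | 6α-isovaleryloxy-4β-hydroxy-14-pivaloyloxydauc-7-en-9-one | CC(C)[C@]1(O)CC[C@]2(C)CC(=O)C(COC(=O)C(C)(C)C)=C[C@H](OC(=O)CC(C)C)[C@@H]12 | intermediate
25 | 6α-isovaleryloxy-14-pivaloyloxydauc-7-ene-4β,9β-diol | CC(C)[C@]1(O)CC[C@]2(C)C[C@@H](O)C(COC(=O)C(C)(C)C)=C[C@H](OC(=O)CC(C)C)[C@@H]12 | intermediate
26 | 9β-methanesulfonate of 25 | CC(C)[C@]1(O)CC[C@]2(C)C[C@@H](OS(C)(=O)=O)C(COC(=O)C(C)(C)C)=C[C@H](OC(=O)CC(C)C)[C@@H]12 | intermediate (not isolated)
27 | 6α-isovaleryloxy-14-pivaloyloxydauca-7,9-dien-4β-ol | CC(C)[C@]1(O)CC[C@]2(C)C=CC(COC(=O)C(C)(C)C)=C[C@H](OC(=O)CC(C)C)[C@@H]12 | intermediate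
28 | 6α-isovaleryloxy-14-pivaloyloxydauc-7-ene-4β,9α,10α-triol | CC(C)[C@]1(O)CC[C@]2(C)[C@H](O)[C@H](O)C(COC(=O)C(C)(C)C)=C[C@H](OC(=O)CC(C)C)[C@@H]12 | intermediate
29 | 6α-isovaleryloxydauc-8(14)-ene-4β,9α,10α-triol (CNP0204264.1) | C=C1C[C@H](OC(=O)CC(C)C)[C@@H]2[C@](C)(CC[C@@]2(O)C(C)C)[C@H](O)[C@@H]1O | target

Total step count: 16. Longest linear sequence: 16 steps (1 to 29).

**Steps most likely to fail**

Step 9. Electron transfer may cleave the fusion bond C1-C5 instead of C5-C15, or it may reach the dienylic pivalate. The extended enolate may be protonated at C7 or C9 or from the β face. The β,γ-unsaturated ketone may also slip into conjugation or epimerise at C5 during work-up. The fallback sets out from 17 and comes back at 18, and it opens the cyclopropyl ketone in a polar way instead of by electron transfer. Me3SiI (CH2Cl2, -78 to -40 °C) silylates the carbonyl oxygen, and iodide attacks the unhindered methylene C15 in an SN2 sense (homoconjugate addition). This attack at C15 breaks the activated C5-C15 bond and gives the iodomethyl silyl trienol ether F1. Buffered hydrolysis gives the iodomethyl ketone F2. Radical deiodination (n-Bu3SnH, Et3B, air, toluene, 0 °C) then turns CH2I into the C15 methyl of 18.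

Step 10. The basic reagent may enolise the doubly activated C5-H, which would return, epimerise or conjugate the ketone. β-Hydride transfer may reduce the hindered carbonyl, and the pivalate may be attacked. The fallback sets out from 18 and comes back at 22. The slimmer, less basic sp2 nucleophile isopropenylmagnesium bromide, which has no β-hydride to transfer (LaCl3·2LiCl, THF, -20 °C), adds from the α face and gives the isopropenyl carbinol F3. Photo-oxygenation and amine treatment as in step 11 give the endoperoxide F4 and then the hydroxy enone F5, since a 1,1-disubstituted alkene reacts far more slowly with singlet oxygen than the cyclic diene. Homogeneous hydrogenation with RhCl(PPh3)3 (H2, toluene, rt) saturates only the 1,1-disubstituted alkene, leaves the trisubstituted enone untouched, and gives 22.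

Step 16. Hydride may be transferred to the primary terminus C14, which would leave an endocyclic 8-methyl alkene. The C6 ester may ionise or be lost by 1,4-elimination from the allyl complex, and the free diol may be O-allylated. The fallback sets out from 28 and comes back at 29, and it avoids allylpalladium chemistry altogether.
- The diol is masked as the acetonide F6 (2,2-dimethoxypropane, PPTS, CH2Cl2).
- Both esters are removed with i-Bu2AlH (CH2Cl2, -78 to 0 °C) to give the triol F7.
- The primary allylic alcohol alone undergoes Mitsunobu displacement by 2-nitrobenzenesulfonylhydrazide (PPh3, DEAD, THF, -30 °C) to give the sulfonylhydrazine F8.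
- On warming, F8 loses the sulfinic acid to give the allylic diazene F9.
- Retro-ene loss of dinitrogen from F9 necessarily places hydrogen on C7 and the double bond at C8=C14, giving the methylene alcohol F10.
- Acylation as in step 12 gives the ester F11, and aqueous acetic acid (40 °C) frees the diol to give 29.

**Further compounds**
F1 | step 9 | iodomethyl silyl trienol ether (C4-OSiMe3, C4=C5, C1-CH2I) | C[Si](C)(C)OC1=C2C=CC(COC(=O)C(C)(C)C)=CC[C@@]2(CI)CC1
F2 | step 9 | 1β-iodomethyl-5α-H dien-4-one | O=C1CC[C@]2(CI)CC=C(COC(=O)C(C)(C)C)C=C[C@@H]12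
F3 | step 10 | 4α-isopropenyl-4β-ol analogue of 20 | C=C(C)[C@]1(O)CC[C@]2(C)CC=C(COC(=O)C(C)(C)C)C=C[C@@H]12
F4 | step 10 | 4α-isopropenyl analogue of endoperoxide 21 | C=C(C)[C@]1(O)CC[C@]2(C)C[C@@H]3OO[C@@H](C=C3COC(=O)C(C)(C)C)[C@@H]12
F5 | step 10 | 4α-isopropenyl analogue of hydroxy enone 22 | C=C(C)[C@]1(O)CC[C@]2(C)CC(=O)C(COC(=O)C(C)(C)C)=C[C@H](O)[C@@H]12
F6 | step 16 | 9α,10α-acetonide of 28 | CC(C)[C@]1(O)CC[C@]2(C)[C@@H]3OC(C)(C)O[C@@H]3C(COC(=O)C(C)(C)C)=C[C@H](OC(=O)CC(C)C)[C@@H]12
F7 | step 16 | 9α,10α-acetonide 4β,6α,14-triol | CC(C)[C@]1(O)CC[C@]2(C)[C@@H]3OC(C)(C)O[C@@H]3C(CO)=C[C@H](O)[C@@H]12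
F8 | step 16 | C14 N-(2-nitrobenzenesulfonyl)hydrazine | CC(C)[C@]1(O)CC[C@]2(C)[C@@H]3OC(C)(C)O[C@@H]3C(CN(N)S(=O)(=O)c3ccccc3[N+](=O)[O-])=C[C@H](O)[C@@H]12
F9 | step 16 | C14 allylic diazene | CC(C)[C@]1(O)CC[C@]2(C)[C@@H]3OC(C)(C)O[C@@H]3C(CN=N)=C[C@H](O)[C@@H]12
F10 | step 16 | 8(14)-methylene 4β,6α-diol acetonide | CC(C)[C@]1(O)CC[C@]2(C)[C@@H]3OC(C)(C)O[C@@H]3C(=C)C[C@H](O)[C@@H]12
F11 | step 16 | 9α,10α-acetonide of 29 | CC(C)[C@]1(O)CC[C@]2(C)[C@@H]3OC(C)(C)O[C@@H]3C(=C)C[C@H](OC(=O)CC(C)C)[C@@H]12
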